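**Retrosynthetic overview**

1. Target ⇐ trans-hydrindenone 18 by late oxygenation (SeO2 allylic hydroxylation at C6, enolate hydroxylation at C1) and double esterification with (R)-2-methylbutanoic acid.
2. Five-membered ring (C2–C3 bond, E-ethylidene) ⇐ photochemical acyl-radical 5-exo-dig closure of acid 17 onto a propynyl group; this ring is formed last, on the finished six-membered ring.
3. Oxirane ⇐ C5–OH-directed epoxidation of the isopropenyl group; C7 methylidene ⇐ ketone.
4. C3a–C3 and C7a–C1 bonds ⇐ hydroxyl-directed conjugate alkynylation / enolate alkylation of hydroxy enone 9.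
5. Enone 9 ⇐ (+)-nopinone 1 (from (−)-β-pinene): C5 oxygen set on the rigid bicycle, then cyclobutane opening (the cyclobutane is a masked isopropenyl group and a masked regiodefined enolate).

Assumption: (R)-2-methylbutanoic acid, (Z)-3-methylpent-2-enoic acid and 2-(trimethylsilyl)ethyl bromoacetate are bought as such.
Convention: locants C1–C7a in the text are those of the target hydrindane; α/β are the two ring faces, the C4 side chain being β.

This route is a paper proposal: nothing here has been run, and the stereochemical outcomes of steps 5, 7, 10, 11 and 12 are reasoned predictions, not established results.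

**Route**

Step 1
Reactants: 1 (1R,5S)-6,6-dimethylbicyclo[3.1.1]heptan-2-one ((+)-nopinone)
Product: 2 (1R,5R)-6,6-dimethylbicyclo[3.1.1]hept-3-en-2-one ((+)-apoverbenone)
Conditions: IBX·MPO (1.5 equiv), DMSO, 25 °C
Reagents that add atoms: none
Why: IBX dehydrogenation of a ketone (Nicolaou) can only desaturate C3–C4 because C1 is a bridgehead, and it touches no stereocenter.

Step 2
Reactants: 2 (1R,5R)-6,6-dimethylbicyclo[3.1.1]hept-3-en-2-one
Product: 4 (1R,4R,5S)-4-hydroxy-6,6-dimethylbicyclo[3.1.1]heptan-2-one, via boryl ketone 3 (not isolated)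
Conditions: B2pin2, CuCl (5 mol%), Xantphos (5 mol%), NaOtBu (10 mol%), MeOH, THF, 25 °C; then NaBO3·4H2O, THF/H2O, 25 °C
Reagents that add atoms: bis(pinacolato)diboron (boron of 3), CC1(C)OB(OC1(C)C)B1OC(C)(C)C(C)(C)O1; sodium perborate (oxygen of 4), [Na+].[O-]OB=O
Why: Copper-catalysed conjugate borylation followed by stereoretentive perborate oxidation; the boryl-copper species adds to the enone face away from the gem-dimethyl bridge, which fixes the future C5 oxygen α, trans to the future isopropenyl group.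

Step 3
Reactants: 4 (1R,4R,5S)-4-hydroxy-6,6-dimethylbicyclo[3.1.1]heptan-2-one
Product: 7 (4S,5R)-4-(prop-1-en-2-yl)-1,5-bis(trimethylsilyloxy)cyclohex-1-ene, via trimethylsilyl ether 5 (not isolated), via tertiary iodide 6 (not isolated)
Conditions: BSA (0.6 equiv), CH2Cl2, 25 °C; Me3SiI (1.2 equiv), −20 → 0 °C; then DBU (2 equiv), 40 °C
Reagents that add atoms: N,O-bis(trimethylsilyl)acetamide, CC(=N[Si](C)(C)C)O[Si](C)(C)C; iodotrimethylsilane, C[Si](C)(C)I
Why: After O-silylation, Me3SiI opens the strained C1–C6 cyclobutane bond next to the carbonyl (homo-conjugate iodosilane opening of a strained ketone) to a regiodefined silyl enol ether and a tertiary iodide, and E2 elimination with DBU unveils the isopropenyl group; the nopinone C5 stereocenter becomes C4 of the target untouched.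

Step 4
Reactants: 7 (4S,5R)-4-(prop-1-en-2-yl)-1,5-bis(trimethylsilyloxy)cyclohex-1-ene
Product: 9 (4S,5R)-5-hydroxy-4-(prop-1-en-2-yl)cyclohex-2-en-1-one, via silyl-protected enone 8 (not isolated)
Conditions: Pd(OAc)2 (10 mol%), O2 (1 atm), DMSO, 25 °C; then citric acid, MeOH, 0 °C
Reagents that add atoms: none
Why: Saegusa–Ito oxidation (aerobic Larock variant) of the regiodefined silyl enol ether places the enone on the C7a/C3a side, and mild methanolysis frees the C5 hydroxyl without touching a stereocenter.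

Step 5
Reactants: 9 (4S,5R)-5-hydroxy-4-(prop-1-en-2-yl)cyclohex-2-en-1-one; 10 2-(trimethylsilyl)ethyl bromoacetate
Product: 12 2-(trimethylsilyl)ethyl [(1β,2α,3β,4α)-4-hydroxy-6-oxo-3-(prop-1-en-2-yl)-2-(prop-1-ynyl)cyclohexyl]acetate, via aluminium enolate 11 (not isolated)
Conditions: Me2AlC≡CMe (2.5 equiv, from MeC≡CLi and Me2AlCl), toluene/Et2O, −40 → 0 °C; MeLi, −78 °C, then 10, DMPU, −78 → −20 °C; work-up; DBU (0.1 equiv), CH2Cl2, 25 °C
Reagents that add atoms: dimethyl(prop-1-yn-1-yl)aluminium, CC#C[Al](C)C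
Why: Tandem vicinal difunctionalisation: the aluminium alkoxide formed at O5 delivers its propynyl group to C3a on its own α face, which is also anti to the adjacent isopropenyl group (hydroxyl-directed alkynylalane conjugate addition, known for 4-hydroxycyclopentenones), the regiodefined enolate is C-alkylated as its lithium aluminate, and base equilibration puts the C7a side chain equatorial, trans to the propynyl group.

Step 6
Reactants: 12 2-(trimethylsilyl)ethyl [(1β,2α,3β,4α)-4-hydroxy-6-oxo-3-(prop-1-en-2-yl)-2-(prop-1-ynyl)cyclohexyl]acetate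
Product: 13 2-(trimethylsilyl)ethyl [(1β,2α,3β,4α)-4-hydroxy-6-methylidene-3-(prop-1-en-2-yl)-2-(prop-1-ynyl)cyclohexyl]acetate
Conditions: Zn, CH2Br2, TiCl4, THF/CH2Cl2, 0 → 25 °C
Reagents that add atoms: dibromomethane, BrCBr
Why: Takai–Lombardo methylenation is non-basic, so the β-hydroxy ketone and the epimerisable C7a center survive, and ester, alkyne and isopropenyl group are left alone.

Step 7
Reactants: 13 2-(trimethylsilyl)ethyl [(1β,2α,3β,4α)-4-hydroxy-6-methylidene-3-(prop-1-en-2-yl)-2-(prop-1-ynyl)cyclohexyl]acetate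
Product: 14 2-(trimethylsilyl)ethyl [(1β,2α,3β,4α)-4-hydroxy-6-methylidene-3-[(2R)-2-methyloxiran-2-yl]-2-(prop-1-ynyl)cyclohexyl]acetate
Conditions: VO(acac)2 (5 mol%), tBuOOH (1.3 equiv), CH2Cl2, 0 → 25 °C
Reagents that add atoms: tert-butyl hydroperoxide, CC(C)(C)OO
Why: Vanadium-catalysed hydroxyl-directed epoxidation of a homoallylic alcohol (Sharpless–Mihelich): the equatorial C5–O–V peroxide reaches the freely rotating isopropenyl group in the rotamer with C4–H eclipsing the =CH2, which should give the (R)-oxirane, while the ring methylidene lies in the ring plane out of reach of the equatorial oxygen.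

Step 8
Reactants: 14 2-(trimethylsilyl)ethyl [(1β,2α,3β,4α)-4-hydroxy-6-methylidene-3-[(2R)-2-methyloxiran-2-yl]-2-(prop-1-ynyl)cyclohexyl]acetate; 15 (2Z)-3-methylpent-2-enoic acid
Product: 16 2-(trimethylsilyl)ethyl [(1β,2α,3β,4α)-6-methylidene-4-[(2Z)-3-methylpent-2-enoyloxy]-3-[(2R)-2-methyloxiran-2-yl]-2-(prop-1-ynyl)cyclohexyl]acetate
Conditions: DIC, DMAP (0.1 equiv), CH2Cl2, 0 → 25 °C
Reagents that add atoms: none
Why: Steglich esterification of the only free hydroxyl; low temperature and catalytic DMAP are chosen to keep the Z geometry of the β,β-disubstituted enoate.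

Step 9
Reactants: 16 2-(trimethylsilyl)ethyl [(1β,2α,3β,4α)-6-methylidene-4-[(2Z)-3-methylpent-2-enoyloxy]-3-[(2R)-2-methyloxiran-2-yl]-2-(prop-1-ynyl)cyclohexyl]acetate
Product: 17 [(1β,2α,3β,4α)-6-methylidene-4-[(2Z)-3-methylpent-2-enoyloxy]-3-[(2R)-2-methyloxiran-2-yl]-2-(prop-1-ynyl)cyclohexyl]acetic acid
Conditions: Bu4NF (1.5 equiv), THF, 0 °C; dil. HCl work-up
Reagents that add atoms: none
Why: Fluoride-induced β-elimination of the 2-(trimethylsilyl)ethyl ester frees the acid and leaves the enoate ester, the oxirane and the alkenes alone.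

Step 10
Reactants: 17 [(1β,2α,3β,4α)-6-methylidene-4-[(2Z)-3-methylpent-2-enoyloxy]-3-[(2R)-2-methyloxiran-2-yl]-2-(prop-1-ynyl)cyclohexyl]acetic acid
Product: 18 (3E)-3-ethylidene-7-methylidene-4β-[(2R)-2-methyloxiran-2-yl]-2-oxo-(3aβ-H,7aα-H)-octahydroinden-5α-yl (2Z)-3-methylpent-2-enoate
Conditions: [Ir(dF(CF3)ppy)2(dtbbpy)]PF6 (1 mol%), PPh3 (1.3 equiv), 2,4,6-collidine, 2,4,6-triisopropylbenzenethiol (10 mol%), MeCN/PhMe, blue LED (450 nm), 20 °C
Reagents that add atoms: none
Why: Proposed new method: the excited iridium photocatalyst oxidises PPh3, the phosphine radical cation adds to the carboxylate and the phosphoranyl radical fragments to Ph3P=O and a primary-alkyl acyl radical (slow to decarbonylate), which closes 5-exo-dig onto the propynyl carbon attached to C3a (the ring methylidene would need a 4-exo or 5-endo closure), and the fast-inverting vinyl radical takes hydrogen from the hindered thiol on the open carbonyl side so that the methyl ends cis to C3a (E) while the thiyl radical closes the photoredox cycle; the ring fusion is already trans in 17, and the closest known chemistry is the photoredox phosphine-mediated deoxygenative hydroacylation of alkenes with carboxylic acids and the classical acyl selenide to alkyne radical cyclization, neither shown for an acid-derived acyl radical closing onto an unactivated internal alkyne.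

Step 11
Reactants: 18 (3E)-3-ethylidene-7-methylidene-4β-[(2R)-2-methyloxiran-2-yl]-2-oxo-(3aβ-H,7aα-H)-octahydroinden-5α-yl (2Z)-3-methylpent-2-enoate
Product: 19 (3E)-3-ethylidene-6α-hydroxy-7-methylidene-4β-[(2R)-2-methyloxiran-2-yl]-2-oxo-(3aβ-H,7aα-H)-octahydroinden-5α-yl (2Z)-3-methylpent-2-enoate
Conditions: SeO2 (0.3 equiv), tBuOOH (2 equiv), CH2Cl2, 0 → 25 °C
Reagents that add atoms: tert-butyl hydroperoxide, CC(C)(C)OO
Why: Sharpless SeO2/tBuOOH allylic hydroxylation (ene reaction then 2,3-sigmatropic shift) of the electron-rich 1,1-disubstituted alkene prefers the ring CH2 over the ring CH and removes the axial C6–H, so oxygen returns on the same axial α face, cis to the C5 ester; the two electron-poor enone and enoate alkenes do not react.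

Step 12
Reactants: 19 (3E)-3-ethylidene-6α-hydroxy-7-methylidene-4β-[(2R)-2-methyloxiran-2-yl]-2-oxo-(3aβ-H,7aα-H)-octahydroinden-5α-yl (2Z)-3-methylpent-2-enoate
Product: 21 (3E)-3-ethylidene-1β,6α-dihydroxy-7-methylidene-4β-[(2R)-2-methyloxiran-2-yl]-2-oxo-(3aβ-H,7aα-H)-octahydroinden-5α-yl (2Z)-3-methylpent-2-enoate, via dilithium enolate 20 (not isolated)
Conditions: LiN(SiMe3)2 (2.2 equiv), THF, −78 °C; then 3-phenyl-2-(phenylsulfonyl)oxaziridine (racemic), −78 °C; NH4Cl
Reagents that add atoms: 3-phenyl-2-(phenylsulfonyl)oxaziridine, O=S(=O)(N1OC1c1ccccc1)c1ccccc1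
Why: Kinetic deprotonation gives the cross-conjugated C1 enolate (the C6 alkoxide is inert at −78 °C), and Davis oxaziridine hydroxylation should occur on the β face, anti to the axial C7a–H, which also leaves only hydrogen in the plane next to the ring methylidene.

Step 13
Reactants: 21 (3E)-3-ethylidene-1β,6α-dihydroxy-7-methylidene-4β-[(2R)-2-methyloxiran-2-yl]-2-oxo-(3aβ-H,7aα-H)-octahydroinden-5α-yl (2Z)-3-methylpent-2-enoate; 22 (2R)-2-methylbutanoic acid
Product: 23 CNP0274886.3, (3E)-3-ethylidene-7-methylidene-4β-[(2R)-2-methyloxiran-2-yl]-1β,6α-bis[(2R)-2-methylbutanoyloxy]-2-oxo-(3aβ-H,7aα-H)-octahydroinden-5α-yl (2Z)-3-methylpent-2-enoate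
Conditions: 22 (4 equiv), DIC, DMAP (0.2 equiv), CH2Cl2, 0 → 25 °C
Reagents that add atoms: none
Why: Double Steglich esterification of the two remaining hydroxyls with the bought (R)-acid installs both 2-methylbutanoates, and the C1 center, now α to the ketone, sits in its less crowded β orientation.

**Compound list**

1 | (1R,5S)-6,6-dimethylbicyclo[3.1.1]heptan-2-one ((+)-nopinone) | O=C1[C@@H]2C[C@H](CC1)C2(C)C | starting material
2 | (1R,5R)-6,6-dimethylbicyclo[3.1.1]hept-3-en-2-one ((+)-apoverbenone) | O=C1[C@@H]2C[C@H](C=C1)C2(C)C | intermediate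
3 | (1R,4R,5R)-6,6-dimethyl-4-(4,4,5,5-tetramethyl-1,3,2-dioxaborolan-2-yl)bicyclo[3.1.1]heptan-2-one | O=C1[C@@H]2C[C@H]([C@H](B3OC(C)(C)C(C)(C)O3)C1)C2(C)C | intermediate
4 | (1R,4R,5S)-4-hydroxy-6,6-dimethylbicyclo[3.1.1]heptan-2-one | O=C1[C@@H]2C[C@H]([C@H](O)C1)C2(C)C | intermediate
5 | (1R,4R,5S)-6,6-dimethyl-4-(trimethylsilyloxy)bicyclo[3.1.1]heptan-2-one | O=C1[C@@H]2C[C@H]([C@H](O[Si](C)(C)C)C1)C2(C)C | intermediate
6 | (4R,5R)-4-(2-iodopropan-2-yl)-1,5-bis(trimethylsilyloxy)cyclohex-1-ene | C[Si](C)(C)OC1=CC[C@@H](C(C)(C)I)[C@H](O[Si](C)(C)C)C1 | intermediate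
7 | (4S,5R)-4-(prop-1-en-2-yl)-1,5-bis(trimethylsilyloxy)cyclohex-1-ene | C[Si](C)(C)OC1=CC[C@@H](C(C)=C)[C@H](O[Si](C)(C)C)C1 | intermediate
8 | (4S,5R)-4-(prop-1-en-2-yl)-5-(trimethylsilyloxy)cyclohex-2-en-1-one | O=C1C=C[C@@H](C(C)=C)[C@H](O[Si](C)(C)C)C1 | intermediate
9 | (4S,5R)-5-hydroxy-4-(prop-1-en-2-yl)cyclohex-2-en-1-one | O=C1C=C[C@@H](C(C)=C)[C@H](O)C1 | intermediate
10 | 2-(trimethylsilyl)ethyl bromoacetate | BrCC(=O)OCC[Si](C)(C)C | starting material
11 | methylaluminium chelate of the C5 alkoxide and C7 enolate of the 3aα-propynyl conjugate adduct | C[Al]1OC2=C[C@H](C#CC)[C@@H](C(C)=C)[C@@H](C2)O1 | intermediate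
12 | 2-(trimethylsilyl)ethyl [(1β,2α,3β,4α)-4-hydroxy-6-oxo-3-(prop-1-en-2-yl)-2-(prop-1-ynyl)cyclohexyl]acetate | O=C1[C@@H](CC(=O)OCC[Si](C)(C)C)[C@H](C#CC)[C@@H](C(C)=C)[C@H](O)C1 | intermediate
13 | 2-(trimethylsilyl)ethyl [(1β,2α,3β,4α)-4-hydroxy-6-methylidene-3-(prop-1-en-2-yl)-2-(prop-1-ynyl)cyclohexyl]acetate | C=C1[C@@H](CC(=O)OCC[Si](C)(C)C)[C@H](C#CC)[C@@H](C(C)=C)[C@H](O)C1 | intermediate
14 | 2-(trimethylsilyl)ethyl [(1β,2α,3β,4α)-4-hydroxy-6-methylidene-3-[(2R)-2-methyloxiran-2-yl]-2-(prop-1-ynyl)cyclohexyl]acetate | C=C1[C@@H](CC(=O)OCC[Si](C)(C)C)[C@H](C#CC)[C@@H]([C@]2(C)CO2)[C@H](O)C1 | intermediate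
15 | (2Z)-3-methylpent-2-enoic acid | OC(=O)/C=C(/C)CC | starting material
16 | 2-(trimethylsilyl)ethyl [(1β,2α,3β,4α)-6-methylidene-4-[(2Z)-3-methylpent-2-enoyloxy]-3-[(2R)-2-methyloxiran-2-yl]-2-(prop-1-ynyl)cyclohexyl]acetate | C=C1[C@@H](CC(=O)OCC[Si](C)(C)C)[C@H](C#CC)[C@@H]([C@]2(C)CO2)[C@H](OC(=O)/C=C(/C)CC)C1 | intermediate
17 | [(1β,2α,3β,4α)-6-methylidene-4-[(2Z)-3-methylpent-2-enoyloxy]-3-[(2R)-2-methyloxiran-2-yl]-2-(prop-1-ynyl)cyclohexyl]acetic acid | C=C1[C@@H](CC(=O)O)[C@H](C#CC)[C@@H]([C@]2(C)CO2)[C@H](OC(=O)/C=C(/C)CC)C1 | intermediate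
18 | (3E)-3-ethylidene-7-methylidene-4β-[(2R)-2-methyloxiran-2-yl]-2-oxo-(3aβ-H,7aα-H)-octahydroinden-5α-yl (2Z)-3-methylpent-2-enoate | C=C1[C@@H]2[C@H](/C(=C\C)C(=O)C2)[C@@H]([C@]2(C)CO2)[C@H](OC(=O)/C=C(/C)CC)C1 | intermediate
19 | 6α-hydroxy derivative of 18 | C=C1[C@@H]2[C@H](/C(=C\C)C(=O)C2)[C@@H]([C@]2(C)CO2)[C@H](OC(=O)/C=C(/C)CC)[C@@H]1O | intermediate
20 | dilithium C6 alkoxide / C1 enolate of 19 | C=C1[C@@H]2[C@H](/C(=C\C)C(O[Li])=C2)[C@@H]([C@]2(C)CO2)[C@H](OC(=O)/C=C(/C)CC)[C@@H]1O[Li] | intermediate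
21 | 1β,6α-dihydroxy derivative of 18 | C=C1[C@@H]2[C@H](/C(=C\C)C(=O)[C@@H]2O)[C@@H]([C@]2(C)CO2)[C@H](OC(=O)/C=C(/C)CC)[C@@H]1O | intermediate
22 | (2R)-2-methylbutanoic acid | OC(=O)[C@H](C)CC | starting material
23 | CNP0274886.3 | C=C1[C@@H]2[C@H](/C(=C\C)C(=O)[C@@H]2OC(=O)[C@H](C)CC)[C@@H]([C@]2(C)CO2)[C@H](OC(=O)/C=C(/C)CC)[C@@H]1OC(=O)[C@H](C)CC | target

**Step count**

Total steps: 13. Longest linear sequence: 13 (1 → 23).

**Three steps most likely to fail**

Step 10 (the new photochemical ring closure). The thiol may reduce the acyl radical to the aldehyde before it cyclizes, the phosphine radical cation may attack the alkyne or the oxirane, and the ethylidene geometry depends on where the vinyl radical is quenched. The fallback uses known chemistry, sets out from 17 and comes back at 18. The acid is converted with PhSeSePh and PBu3 into the Se-phenyl selenoester F7, which is cyclized with (Me3Si)3SiH and AIBN in benzene at 80 °C. This is the classical acyl selenide 5-exo-dig radical cyclization onto an alkyne, and the bulky silane again delivers hydrogen from the carbonyl side.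

Step 3 (cyclobutane opening with a β-silyloxy group present). The silyl ether at C5 could be lost by ionisation or elimination under Me3SiI, and the elimination of HI may give some isopropylidene isomer. The fallback sets out from 3, isolated instead of being oxidised, and comes back at 9, so that no β-oxygen is present during the Lewis-acid step. Me3SiI opens the boronate to the tertiary iodide boronate F1, and DBU converts it into the silyl enol ether boronate F2. Aerobic Pd(OAc)2 dehydrogenation gives the boryl enone F3, and Me3NO (or H2O2 at pH 7) then oxidises the C–B bond with retention to 9.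

Step 5 (directed three-component coupling). The alane may add 1,2 to the ketone, delivery from the more remote C5 alkoxide may be less efficient than in the known 4-hydroxycyclopentenone cases, and the aluminate enolate may alkylate sluggishly. The fallback sets out from 9 and comes back at 12. The hydroxyl is protected as the triethylsilyl ether F4. TBSOTf-promoted conjugate addition of MeC≡CZnBr, relying only on the anti-directing isopropenyl group, gives the tert-butyldimethylsilyl enol ether F5. MeLi then regenerates the regiodefined lithium enolate, which is alkylated with 10 to the keto ester triethylsilyl ether F6. PPTS in MeOH removes the silyl ether to give 12 after equilibration at C7a.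

Further compounds
F1 | step 3 | (4R,5R)-type tertiary iodide boronate: 4-(2-iodopropan-2-yl)-5-(pinacolboryl)-1-(trimethylsilyloxy)cyclohex-1-ene | C[Si](C)(C)OC1=CC[C@@H](C(C)(C)I)[C@H](B2OC(C)(C)C(C)(C)O2)C1
F2 | step 3 | silyl enol ether boronate: 5-(pinacolboryl)-4-(prop-1-en-2-yl)-1-(trimethylsilyloxy)cyclohex-1-ene | C[Si](C)(C)OC1=CC[C@@H](C(C)=C)[C@H](B2OC(C)(C)C(C)(C)O2)C1
F3 | step 3 | boryl enone: 5-(pinacolboryl)-4-(prop-1-en-2-yl)cyclohex-2-en-1-one | O=C1C=C[C@@H](C(C)=C)[C@H](B2OC(C)(C)C(C)(C)O2)C1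
F4 | step 5 | triethylsilyl ether of 9 | O=C1C=C[C@@H](C(C)=C)[C@H](O[Si](CC)(CC)CC)C1
F5 | step 5 | tert-butyldimethylsilyl enol ether of the 3aα-propynyl adduct (5-triethylsilyl ether) | CC(C)(C)[Si](C)(C)OC1=C[C@H](C#CC)[C@@H](C(C)=C)[C@H](O[Si](CC)(CC)CC)C1
F6 | step 5 | triethylsilyl ether of 12 | O=C1[C@@H](CC(=O)OCC[Si](C)(C)C)[C@H](C#CC)[C@@H](C(C)=C)[C@H](O[Si](CC)(CC)CC)C1
F7 | step 10 | Se-phenyl selenoester of 17 | C=C1[C@@H](CC(=O)[Se]c2ccccc2)[C@H](C#CC)[C@@H]([C@]3(C)CO3)[C@H](OC(=O)/C=C(/C)CC)C1
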